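**Assumptions.** The SMILES descriptors correspond to (7R,8R), i.e. the threo 8‑O‑4′ series. The Evans auxiliary (S)‑4‑benzyloxazolidin‑2‑one is used as a recoverable chiral reagent, so it is listed under reagents and not numbered.

**Retrosynthetic overview**
1. Target 22 ⇐ acetonide hydrolysis and LiBH4 reduction (imide → C9‑OH, side‑chain ester → CH2OH) of the Evans syn‑aldol adduct 20.
2. Key disconnection C7–C8: aldehyde 10 (ring A plus masked glycerol) + aryloxyacetyl imide 17 (ring B plus C8–C9), joined late by a boron aldol that sets both stereocentres.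
3. 10 ⇐ syringaldehyde 5 + dioxanol 9 (Mitsunobu C–O; 9 from Tris). 17 ⇐ phenol 14 + bromoacetyl imide 16 (SN2 C–O); 14 ⇐ 5 + monomethyl malonate.
4. Syringaldehyde 5 ⇐ p‑cresol (bromination/side‑chain oxidation, then Cu‑catalysed methoxylation).
5. Rings: no ring of the target is built; both arenes come intact from p‑cresol. The only ring made is the temporary 1,3‑dioxane acetonide (step 3), opened in step 13.

**Route**

Step 1
Reactants: 1 p‑cresol
Product: 4 3,5-dibromo-4-hydroxybenzaldehyde, via 2,6-dibromo-4-methylphenol 2 (not isolated), via 2,6-dibromo-4-(dibromomethyl)phenol 3 (not isolated)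
Conditions: Br2 (2.0 eq), o‑dichlorobenzene, 30–40 °C; Br2 (2.1 eq), 150–160 °C; H2O, 100 °C
Reagents that add atoms: bromine, BrBr; water, O
Why: Electrophilic aromatic bromination ortho to the OH, then high‑temperature side‑chain bromination to the benzal bromide and hydrolysis of the gem‑dibromide gives the aldehyde.

Step 2
Reactants: 4 3,5-dibromo-4-hydroxybenzaldehyde
Product: 5 syringaldehyde (4-hydroxy-3,5-dimethoxybenzaldehyde)
Conditions: NaOMe (5 eq), CuCl (0.2 eq), DMF/MeOH, 110 °C; aq HCl work‑up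
Reagents that add atoms: sodium methoxide, [Na+].[O-]C
Why: Cu(I)‑catalysed Ullmann‑type methoxylation replaces both aryl bromides, and the para‑phenoxide protects the aldehyde from Cannizzaro chemistry.

Step 3
Reactants: 6 tris(hydroxymethyl)aminomethane
Product: 7 (5-amino-2,2-dimethyl-1,3-dioxan-5-yl)methanol
Conditions: Me2C(OMe)2 (1.1 eq), TsOH·H2O (1.05 eq), DMF, rt; then Et3N
Reagents that add atoms: 2,2-dimethoxypropane, COC(C)(C)OC
Why: Acid‑mediated transketalisation closes the six‑membered 1,3‑acetonide while the amine is held as its ammonium salt.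

Step 4
Reactants: 7 (5-amino-2,2-dimethyl-1,3-dioxan-5-yl)methanol
Product: 8 2,2-dimethyl-1,3-dioxan-5-one
Conditions: NaIO4 (1.05 eq), KH2PO4, H2O, 0 °C → rt
Reagents that add atoms: water, O
Why: Periodate cleavage of the 1,2‑amino alcohol removes the CH2OH carbon as formaldehyde, and the resulting imine hydrolyses to the ketone.

Step 5
Reactants: 8 2,2-dimethyl-1,3-dioxan-5-one
Product: 9 2,2-dimethyl-1,3-dioxan-5-ol
Conditions: NaBH4, MeOH, 0 °C
Reagents that add atoms: none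
Why: Simple hydride reduction of the ketone; the carbinol carbon is not a stereocentre.

Step 6
Reactants: 5 syringaldehyde; 9 2,2-dimethyl-1,3-dioxan-5-ol
Product: 10 4-[(2,2-dimethyl-1,3-dioxan-5-yl)oxy]-3,5-dimethoxybenzaldehyde
Conditions: PPh3 (1.5 eq), DIAD (1.5 eq), THF, 0 °C → rt
Reagents that add atoms: none
Why: Mitsunobu etherification; the acidic phenol (pKa about 7) displaces the activated secondary alcohol at the symmetric C5 of the dioxane, so no stereochemical issue arises.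

Step 7
Reactants: 5 syringaldehyde; 11 monomethyl malonate
Product: 13 methyl (E)-sinapate, via arylidene malonate half-ester 12 (not isolated)
Conditions: pyridine, piperidine (0.1 eq), 70 °C
Reagents that add atoms: none
Why: Knoevenagel–Doebner condensation followed by decarboxylation of the free acid gives the thermodynamically favoured E‑cinnamate ester directly.

Step 8
Reactants: 13 methyl (E)-sinapate
Product: 14 methyl 3-(4-hydroxy-3,5-dimethoxyphenyl)propanoate
Conditions: H2 (1 atm), 10% Pd/C, EtOAc/MeOH, rt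
Reagents that add atoms: none
Why: Catalytic hydrogenation saturates the conjugated alkene only; arene, ester and phenol are untouched.

Step 9
Reactants: 15 bromoacetyl bromide
Product: 16 (S)-4-benzyl-3-(2-bromoacetyl)oxazolidin-2-one
Conditions: (S)-4-benzyloxazolidin-2-one, n‑BuLi (1.0 eq), THF, −78 °C; then 15, −78 → 0 °C
Reagents that add atoms: (S)-4-benzyloxazolidin-2-one, O=C1N[C@@H](Cc2ccccc2)CO1
Why: N‑acylation of the lithiated oxazolidinone by the acyl bromide, which reacts far faster than the alkyl bromide at −78 °C.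

Step 10
Reactants: 14 methyl 3-(4-hydroxy-3,5-dimethoxyphenyl)propanoate; 16 (S)-4-benzyl-3-(2-bromoacetyl)oxazolidin-2-one
Product: 17 methyl 3-[4-{2-[(4S)-4-benzyl-2-oxooxazolidin-3-yl]-2-oxoethoxy}-3,5-dimethoxyphenyl]propanoate
Conditions: K2CO3 (1.5 eq), acetone, rt
Reagents that add atoms: none
Why: Williamson‑type SN2 O‑alkylation of the phenoxide by the highly activated α‑bromo imide under mild base that spares the methyl ester.

Step 11
Reactants: 17 aryloxyacetyl imide; 10 4-[(2,2-dimethyl-1,3-dioxan-5-yl)oxy]-3,5-dimethoxybenzaldehyde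
Product: 20 (4S)-4-benzyl-3-[(2S,3R)-3-hydroxy-3-{4-[(2,2-dimethyl-1,3-dioxan-5-yl)oxy]-3,5-dimethoxyphenyl}-2-{4-(3-methoxy-3-oxopropyl)-2,6-dimethoxyphenoxy}propanoyl]oxazolidin-2-one, via Z-boron enolate 18 (not isolated), via boron aldolate 19 (not isolated)
Conditions: 17, Bu2BOTf (1.2 eq), iPr2NEt (1.4 eq), CH2Cl2, 0 °C; then 10, −78 → 0 °C; pH 7 buffer, MeOH, 30% H2O2, 0 °C
Reagents that add atoms: none
Why: Evans syn‑aldol; the Z(O)‑boron enolate adds through a Zimmerman–Traxler chair on the face away from the (S)‑benzyl group, giving the (2S,3R) "Evans syn" adduct, which is the threo (7R,8R) arrangement of the target.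

Step 12
Reactants: 20 Evans syn‑aldol adduct
Product: 21 (1R,2R)-1-{4-[(2,2-dimethyl-1,3-dioxan-5-yl)oxy]-3,5-dimethoxyphenyl}-2-[4-(3-hydroxypropyl)-2,6-dimethoxyphenoxy]propane-1,3-diol
Conditions: LiBH4 (5 eq), MeOH (5 eq), THF, 0 °C → rt
Reagents that add atoms: none
Why: Borohydride reduction cleaves the imide reductively to the C9 primary alcohol (fast, so no retro‑aldol or epimerisation) and also reduces the side‑chain methyl ester to the 3‑hydroxypropyl group.

Step 13
Reactants: 21 acetonide‑protected pentaol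
Product: 22 (1R,2R)-1-{4-[(1,3-dihydroxypropan-2-yl)oxy]-3,5-dimethoxyphenyl}-2-[4-(3-hydroxypropyl)-2,6-dimethoxyphenoxy]propane-1,3-diol (target)
Conditions: AcOH/H2O/THF (3:1:1), rt → 40 °C
Reagents that add atoms: none
Why: Mild acetal hydrolysis frees the glycerol 1,3‑diol under conditions too weak to ionise the non‑phenolic C7 benzylic alcohol, so the threo configuration is retained.

**Compound list**
1 | p‑cresol | Cc1ccc(O)cc1 | starting material
2 | 2,6-dibromo-4-methylphenol | Cc1cc(Br)c(O)c(Br)c1 | intermediate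
3 | 2,6-dibromo-4-(dibromomethyl)phenol | BrC(Br)c1cc(Br)c(O)c(Br)c1 | intermediate
4 | 3,5-dibromo-4-hydroxybenzaldehyde | O=Cc1cc(Br)c(O)c(Br)c1 | intermediate
5 | syringaldehyde | COc1cc(C=O)cc(OC)c1O | intermediate
6 | tris(hydroxymethyl)aminomethane | NC(CO)(CO)CO | starting material
7 | (5-amino-2,2-dimethyl-1,3-dioxan-5-yl)methanol | CC1(C)OCC(N)(CO)CO1 | intermediate
8 | 2,2-dimethyl-1,3-dioxan-5-one | CC1(C)OCC(=O)CO1 | intermediate
9 | 2,2-dimethyl-1,3-dioxan-5-ol | CC1(C)OCC(O)CO1 | intermediate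
10 | 4-[(2,2-dimethyl-1,3-dioxan-5-yl)oxy]-3,5-dimethoxybenzaldehyde | COc1cc(C=O)cc(OC)c1OC1COC(C)(C)OC1 | intermediate
11 | monomethyl malonate (3-methoxy-3-oxopropanoic acid) | COC(=O)CC(=O)O | starting material
12 | 3-(4-hydroxy-3,5-dimethoxyphenyl)-2-(methoxycarbonyl)acrylic acid (E/Z mixture) | COC(=O)C(=Cc1cc(OC)c(O)c(OC)c1)C(=O)O | intermediate
13 | methyl (E)-sinapate | COC(=O)/C=C/c1cc(OC)c(O)c(OC)c1 | intermediate
14 | methyl 3-(4-hydroxy-3,5-dimethoxyphenyl)propanoate | COC(=O)CCc1cc(OC)c(O)c(OC)c1 | intermediate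
15 | bromoacetyl bromide | BrCC(Br)=O | starting material
16 | (S)-4-benzyl-3-(2-bromoacetyl)oxazolidin-2-one | O=C(CBr)N1[C@@H](Cc2ccccc2)COC1=O | intermediate
17 | methyl 3-[4-{2-[(4S)-4-benzyl-2-oxooxazolidin-3-yl]-2-oxoethoxy}-3,5-dimethoxyphenyl]propanoate | COC(=O)CCc1cc(OC)c(OCC(=O)N2[C@@H](Cc3ccccc3)COC2=O)c(OC)c1 | intermediate
18 | Z‑(di‑n‑butylboryl) enolate of 17 | COC(=O)CCc1cc(OC)c(O/C=C(\OB(CCCC)CCCC)N2[C@@H](Cc3ccccc3)COC2=O)c(OC)c1 | intermediate
19 | O‑(di‑n‑butylboryl) aldolate of 20 | COc1cc([C@@H](OB(CCCC)CCCC)[C@@H](C(=O)N2[C@@H](Cc3ccccc3)COC2=O)Oc2c(OC)cc(CCC(=O)OC)cc2OC)cc(OC)c1OC1COC(C)(C)OC1 | intermediate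
20 | (4S)-4-benzyl-3-[(2S,3R)-3-hydroxy-3-{4-[(2,2-dimethyl-1,3-dioxan-5-yl)oxy]-3,5-dimethoxyphenyl}-2-{4-(3-methoxy-3-oxopropyl)-2,6-dimethoxyphenoxy}propanoyl]oxazolidin-2-one | COc1cc([C@@H](O)[C@@H](C(=O)N2[C@@H](Cc3ccccc3)COC2=O)Oc2c(OC)cc(CCC(=O)OC)cc2OC)cc(OC)c1OC1COC(C)(C)OC1 | intermediate
21 | (1R,2R)-1-{4-[(2,2-dimethyl-1,3-dioxan-5-yl)oxy]-3,5-dimethoxyphenyl}-2-[4-(3-hydroxypropyl)-2,6-dimethoxyphenoxy]propane-1,3-diol | COc1cc([C@@H](O)[C@@H](CO)Oc2c(OC)cc(CCCO)cc2OC)cc(OC)c1OC1COC(C)(C)OC1 | intermediate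
22 | (1R,2R)-1-{4-[(1,3-dihydroxypropan-2-yl)oxy]-3,5-dimethoxyphenyl}-2-[4-(3-hydroxypropyl)-2,6-dimethoxyphenoxy]propane-1,3-diol | COc1cc([C@@H](O)[C@@H](CO)Oc2c(OC)cc(CCCO)cc2OC)cc(OC)c1OC(CO)CO | target

**Step count.** Total: 13 steps. Longest linear sequence: 8 steps (1, 2, 7, 8, 10, 11, 12, 13, from p‑cresol). The other branches are steps 3–6 (glycerol unit and aldehyde 10) and step 9 (bromoacetyl imide).

**Steps most likely to fail, with fallbacks**

Step 6 (Mitsunobu of a hindered 2,6‑dimethoxyphenol at the C5 of a 1,3‑dioxane, where SN2 is slowed by the β‑oxygens and elimination competes). The fallback sets out from 5 and comes back at 10, and builds the glycerol unit by malonate alkylation and reduction instead of a Mitsunobu reaction. Compound 5 is O‑alkylated with dimethyl bromomalonate (K2CO3, acetone) to dimethyl 2-(4-formyl-2,6-dimethoxyphenoxy)malonate F1. Excess NaBH4 in MeOH/THF reduces the aldehyde and both activated esters to 2-[4-(hydroxymethyl)-2,6-dimethoxyphenoxy]propane-1,3-diol F2. The 1,3‑diol is closed with 2,2‑dimethoxypropane/PPTS to {4-[(2,2-dimethyl-1,3-dioxan-5-yl)oxy]-3,5-dimethoxyphenyl}methanol F3, and MnO2 in CH2Cl2 oxidises the benzylic alcohol to 10. Steps 3–5 are then not needed.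

Step 10 (the phenoxide may attack the imide carbonyl of 16 instead of the CH2Br, transferring the bromoacetyl group). The fallback sets out from 14 and comes back at 17, and attaches the auxiliary after the ether bond is made. Compound 14 is alkylated with tert‑butyl bromoacetate (K2CO3, acetone) to methyl 3-{4-[2-(tert-butoxy)-2-oxoethoxy]-3,5-dimethoxyphenyl}propanoate F4. TFA/CH2Cl2 cleaves the tert‑butyl ester to 2-[4-(3-methoxy-3-oxopropyl)-2,6-dimethoxyphenoxy]acetic acid F5. PivCl/Et3N in THF at −20 °C gives the pivalic mixed anhydride F6, which acylates (S)-4-benzyloxazolidin-2-one in the presence of LiCl to give 17. Step 9 is then not needed.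

Step 11 (boron aldol between a hindered α‑(2,6‑dimethoxyphenoxy) enolate and an electron‑rich, poorly electrophilic benzaldehyde). The fallback sets out from 10 (with 14 as the phenol partner) and comes back at 21. It replaces the auxiliary aldol by C8–O bond formation followed by catalytic asymmetric reduction with dynamic kinetic resolution.
- The lithium enolate of methyl acetate (LDA, THF, −78 °C) adds to 10 to give racemic methyl 3-{4-[(2,2-dimethyl-1,3-dioxan-5-yl)oxy]-3,5-dimethoxyphenyl}-3-hydroxypropanoate F7.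
- Dess–Martin oxidation gives the β‑keto ester methyl 3-{4-[(2,2-dimethyl-1,3-dioxan-5-yl)oxy]-3,5-dimethoxyphenyl}-3-oxopropanoate F8.
- NBS gives the racemic α‑bromo β‑keto ester F9.
- Phenol 14 with K2CO3 in acetone displaces the bromide to give the racemic, configurationally labile α‑aryloxy β‑keto ester F10.
- Transfer hydrogenation with RuCl(p‑cymene)[(S,S)‑TsDPEN] in HCO2H/Et3N reduces the aryl ketone under dynamic kinetic resolution to the syn hydroxy diester methyl (2S,3R)-3-{4-[(2,2-dimethyl-1,3-dioxan-5-yl)oxy]-3,5-dimethoxyphenyl}-3-hydroxy-2-[4-(3-methoxy-3-oxopropyl)-2,6-dimethoxyphenoxy]propanoate F11. The catalyst hand is chosen by the usual Noyori sense and would need confirming by Mosher analysis.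
- LiBH4 in THF/MeOH reduces both esters to give 21.

Further compounds
F1 | step 6 | dimethyl 2-(4-formyl-2,6-dimethoxyphenoxy)malonate | COC(=O)C(Oc1c(OC)cc(C=O)cc1OC)C(=O)OC
F2 | step 6 | 2-[4-(hydroxymethyl)-2,6-dimethoxyphenoxy]propane-1,3-diol | OCC(CO)Oc1c(OC)cc(CO)cc1OC
F3 | step 6 | {4-[(2,2-dimethyl-1,3-dioxan-5-yl)oxy]-3,5-dimethoxyphenyl}methanol | CC1(C)OCC(Oc2c(OC)cc(CO)cc2OC)CO1
F4 | step 10 | methyl 3-{4-[2-(tert-butoxy)-2-oxoethoxy]-3,5-dimethoxyphenyl}propanoate | COC(=O)CCc1cc(OC)c(OCC(=O)OC(C)(C)C)c(OC)c1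
F5 | step 10 | 2-[4-(3-methoxy-3-oxopropyl)-2,6-dimethoxyphenoxy]acetic acid | COC(=O)CCc1cc(OC)c(OCC(=O)O)c(OC)c1
F6 | step 10 | pivalic mixed anhydride of F5 | COC(=O)CCc1cc(OC)c(OCC(=O)OC(=O)C(C)(C)C)c(OC)c1
F7 | step 11 | methyl 3-{4-[(2,2-dimethyl-1,3-dioxan-5-yl)oxy]-3,5-dimethoxyphenyl}-3-hydroxypropanoate (racemic) | COC(=O)CC(O)c1cc(OC)c(OC2COC(C)(C)OC2)c(OC)c1
F8 | step 11 | methyl 3-{4-[(2,2-dimethyl-1,3-dioxan-5-yl)oxy]-3,5-dimethoxyphenyl}-3-oxopropanoate | COC(=O)CC(=O)c1cc(OC)c(OC2COC(C)(C)OC2)c(OC)c1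
F9 | step 11 | methyl 2-bromo-3-{4-[(2,2-dimethyl-1,3-dioxan-5-yl)oxy]-3,5-dimethoxyphenyl}-3-oxopropanoate (racemic) | COC(=O)C(Br)C(=O)c1cc(OC)c(OC2COC(C)(C)OC2)c(OC)c1
F10 | step 11 | methyl 3-{4-[(2,2-dimethyl-1,3-dioxan-5-yl)oxy]-3,5-dimethoxyphenyl}-2-[4-(3-methoxy-3-oxopropyl)-2,6-dimethoxyphenoxy]-3-oxopropanoate (racemic) | COC(=O)CCc1cc(OC)c(OC(C(=O)OC)C(=O)c2cc(OC)c(OC3COC(C)(C)OC3)c(OC)c2)c(OC)c1
F11 | step 11 | methyl (2S,3R)-3-{4-[(2,2-dimethyl-1,3-dioxan-5-yl)oxy]-3,5-dimethoxyphenyl}-3-hydroxy-2-[4-(3-methoxy-3-oxopropyl)-2,6-dimethoxyphenoxy]propanoate | COc1cc([C@@H](O)[C@@H](C(=O)OC)Oc2c(OC)cc(CCC(=O)OC)cc2OC)cc(OC)c1OC1COC(C)(C)OC1
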